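## The problem

Compound 62 is a 28-membered macrolactone (C1 carbonyl, ring carbons C2–C27, ring oxygen on C27) with a 1-hydroxyhexyl branch on C2, nine free hydroxyls and a pentaene running from C16 to C25. Twelve stereocentres have to be set: C1′(S), C2(R), C3(S), C5(S), C7(R), C9(S), C11(S), C13(S), C14(R), C15(S), C26(S) and C27(R). In the zigzag they are 3,5-syn, 5,7-anti, 7,9-syn, 9,11-syn, 11,13-syn, 13,14-syn and 14,15-anti. As the structure is drawn, C15 lies cis to C18 across C16=C17 (16Z, methyl trans to C18), while the four other double bonds are E. The polyene therefore cannot come from an unselective olefination followed by iodine equilibration, and it must be kept from acid and light once complete. The skipped carbinols C5, C7 and C9 are too remote to control one another and need reagent control, whereas C14 can control C13 (chelation), C13 can control C11 (directed reduction) and C14 can control C15 (Felkin addition). The fragile sites are the C15 carbinol, which is allylic to the whole pentaene and ionises in acid, the lactone with β-hydroxyls at both C3 and C1′ (retro-aldol, elimination and acyl shift under base), and every β-silyloxy carbonyl compound met on the way. The feature that opens the key step is the C11–C12–C13 unit: C13 is a carbinol syn to the C14 carbinol and 1,3 to C11, which is what remains when a C11 nitrile oxide adds across a C12=C13 olefin under direction from a C14 hydroxyl and the 2-isoxazoline is later unmasked and reduced.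

## Retrosynthesis

Locants are those of 62 throughout. TBS = tert-butyldimethylsilyl, TES = triethylsilyl, Bn = benzyl.

**Protecting groups (62 from 61).** No skeletal bond is cut: all nine hydroxyls are carried as TBS ethers in macrolactone 61. Ketals were set aside because their removal needs aqueous acid, under which the C15 carbinol ionises. The last step must therefore be a single buffered fluoride treatment.

**C21–C22 and the C1–O ester bond (61 from 60, 60 from 50 and 58).** The ring is opened at the single bond in the middle of the pentaene, giving trienyl iodide/dienylstannane 60, and then at the lactone, giving acid 50 and stannyl alcohol 58. A coupling between two sp2 carbons is stereospecific, so the 16Z bond and the four E bonds are fixed inside the fragments. An olefination at C18=C19 or C20=C21 would give E/Z mixtures, and the usual cure by equilibration would scramble C16=C17. Making the hindered ester first, intermolecularly, leaves ring closure to a reaction that does not feel the crowding at C1 and C27. A triene and a diene replace the pentaene until the penultimate step. The forward steps must esterify without epimerising C2 and close the ring by Stille coupling at high dilution.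

**East piece (58 from 51).** C26 and C27 are anti, the pattern of a Fráter–Seebach methylation of ethyl (R)-3-hydroxybutanoate 51. C24=C25 then comes from a Takai olefination and C22=C23 from a Stille coupling with a two-carbon bis-stannyl linchpin, six steps in all.

**C15–C16 (50 from 37 and 43).** Acid 50 is traced through iodide 48 and dienal 47 to the union of C15 aldehyde 37 with (Z)-alkenyl iodide 43. Cutting here brings the awkward Z-trisubstituted olefin in from a small molecule (39, made by trans-hydroalumination of but-2-yn-1-ol 38), where its geometry is guaranteed. A carbometalation or olefination on the full polyol would not give that guarantee. The coupling must add to the aldehyde only (imide present) and set C15 anti to C14 under Felkin control.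

**C2–C3 (37 from 25 and 32).** An auxiliary-controlled syn aldol joins C3 aldehyde 25 to imide 32, which already holds C1′. The neighbouring cut, C2–C1′, would need an anti aldol between a six-carbon aldehyde and an enolate of the entire polyol chain. Imide 32 comes in four steps from methyl 3-oxooctanoate 26 and oxazolidinone 30, with C1′ set by catalytic hydrogenation. The enolate carries a β-silyloxy group and must not eliminate.

**C11–C12 and O–C13 (25 from 18, 18 from 12 and 14).** Aldehyde 25 is isoxazoline 18 after N–O cleavage, 1,3-syn reduction, silylation, debenzylation and oxidation. Isoxazoline 18 is cut into aldoxime 12 and allylic alcohol 14. Compared with an aldol at C11–C12 or C12–C13, this union uses no enolate, so the β-silyloxy groups are safe. It also sets C13 from C14 in the bond-forming step, and it stores the β-hydroxy ketone in a form that survives silylation. The precursors are a linear tris-silyl ether and a four-carbon alkenol. The step must be face-selective at C12=C13 and regioselective, with carbon bonding to C12.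

**C4–C5, C6–C7, C8–C9 (12 from 1) and 14 from 13.** The oxime is built by three rounds of reagent-controlled allylation, silylation and ozonolysis from 3-(benzyloxy)propan-1-ol 1. Alkenol 14 is the mono-silyl ether of (R)-but-3-ene-1,2-diol 13.

## Roads not taken

**Alternative 1:** a two-directional allylation outward from C6. The cut is C4–C5 together with C7–C8. In the forward sense propane-1,3-diol A2 and allyl acetate A3 would be combined under a chiral cyclometalated iridium catalyst, assembled in the flask from [Ir(cod)Cl]2 A4 and a chiral bisphosphine. The product would be (4R,6R)-nona-1,8-diene-4,6-diol A1, the C2–C10 stretch with the anti carbinols of C5 and C7.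
- Merits: two C–C bonds and two stereocentres in one catalytic operation from the alcohol oxidation level; no stoichiometric chiral borane; because A1 is C2-symmetric, a mono-functionalisation at either end gives the same product.
- Weak points for this target: only C5 and C7 are addressed. The two identical olefins of A1 must be told apart in a mono-selective step before one becomes the C3 aldehyde and the other is extended to C9. The hard region C11–C15 is left untouched.
- Comparison: for C3–C9 this road is shorter and more atom-economical than steps 1–8 of the chosen route, and that advantage is real. The chosen plan sets against it a key step that solves C11–C14 and a fully linear, unambiguous differentiation of the chain ends.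

**Alternative 2:** ring closure by alkyne metathesis at C18–C19. The cut is the C18=C19 bond, traced back to a triple bond. The seco ester with two methyl-capped enyne ends A6 would be closed by the alkylidyne [Mo(≡CC6H4OMe)(OSiPh3)3] A8. This would give the 18,19-didehydro macrolactone A5 with loss of but-2-yne A7.
- Merits: ring-closing alkyne metathesis is dependable for large rings, raises no E/Z question at the closure, avoids tin, and keeps a robust enyne in place of the full pentaene until late.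
- Weak points for this target: the alkyne of A5 must then be turned into an E olefin inside a conjugated tetraene-yne. That means a trans-hydrometalation and protodemetalation on a very unsaturated macrocycle, with regiochemical and over-reduction risk and two extra steps. One enyne terminus of A6 sits next to the hindered 16Z olefin. The 13,14-acetonide of A5 needs acid at the end, which the C15 carbinol does not tolerate well.
- Comparison: the ring closure itself is probably more reliable than a Stille macrocyclisation, and A6 is easier to handle than a stannane-bearing seco compound. The chosen plan answers with a coupling that delivers the finished pentaene directly, with every geometry preset and an all-silyl protecting set.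

**Alternative 3:** a dithiane anion relay joining two epoxides at C9. The cut is C8–C9 together with C9–C10. Lithiated 2-(tert-butyldimethylsilyl)-1,3-dithiane A10 would open the C3–C8 epoxide A11. A polar additive would then trigger silyl migration from carbon to the C7 oxygen, and the new C9 anion would open the C10–C15 epoxide A12. The product would be the C3–C15 dithiane A9, with a C7 TBS ether and a free C11 hydroxyl.
- Merits: a one-flask, three-component union of two halves of the polyol, more convergent than any linear chain extension; in A9 the C7 oxygen emerges protected and the C11 oxygen free, so the two are differentiated without extra steps.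
- Weak points for this target: C9 arrives in A9 as a dithioketal. It must be unmasked in the presence of a p-methoxybenzyl ether and an acetonide and then reduced stereoselectively. Epoxides A11 and A12 each need their own multistep synthesis with C5, C7, C11, C13 and C14 already in place, so the C13/C14 problem is moved, not solved. The acetonide again calls for acid at the end.
- Comparison: in convergence this road is better than the chosen one. The chosen plan sets against it a union step that itself creates C13 under control of C14, a masked aldol that tolerates silylation, and one type of protecting group.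

Key step: step 13

Remark: the C16=C17 bond of 62 is treated as Z (C15 cis to C18); oxime 12 is drawn as its E isomer, and any Z isomer gives the same hydroximoyl chloride 15.

## Steps

In names, "TBS-oxy" means (tert-butyldimethylsilyl)oxy.

Step 1
Reactants: 1 3-(benzyloxy)propan-1-ol
Product: 2 3-(benzyloxy)propanal
Conditions: TEMPO (cat.), PhI(OAc)2, CH2Cl2, rt
Reagents that add atoms: none
Why: Oxoammonium (TEMPO) oxidation of a primary alcohol stops at the aldehyde and leaves the benzyl ether alone; the aldehyde is used at once.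

Step 2
Reactants: 2 3-(benzyloxy)propanal
Product: 3 (S)-1-(benzyloxy)hex-5-en-3-ol
Conditions: (−)-Ipc2BOMe, allylMgBr, Et2O, 0 °C to rt; 2, −78 °C; then NaOH, H2O2
Reagents that add atoms: allylmagnesium bromide, C=CC[Mg]Br
Why: Brown allylation: the allylborane of the (+)-α-pinene series adds to the Si face of an unbranched aldehyde through a chair transition state, giving the (S)-carbinol that becomes C5.

Step 3
Reactants: 3 (S)-1-(benzyloxy)hex-5-en-3-ol
Product: 4 (S)-{[1-(benzyloxy)hex-5-en-3-yl]oxy}(tert-butyl)dimethylsilane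
Conditions: TBSCl, imidazole, DMF, rt
Reagents that add atoms: tert-butyldimethylsilyl chloride, CC(C)(C)[Si](C)(C)Cl
Why: Standard silylation of a secondary alcohol; this ether stays until the final fluoride step.

Step 4
Reactants: 4 (S)-{[1-(benzyloxy)hex-5-en-3-yl]oxy}(tert-butyl)dimethylsilane
Product: 5 (R)-5-(benzyloxy)-3-(TBS-oxy)pentanal
Conditions: O3, CH2Cl2, −78 °C; PPh3, −78 °C to rt
Reagents that add atoms: ozone, [O-][O+]=O
Why: Ozonolysis with reductive work-up cuts the terminal olefin to the C7 aldehyde; silyl and benzyl ethers are inert at −78 °C when ozone is not used in excess.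

Step 5
Reactants: 5 (R)-5-(benzyloxy)-3-(TBS-oxy)pentanal
Product: 6 (4R,6R)-8-(benzyloxy)-6-(TBS-oxy)oct-1-en-4-ol
Conditions: (+)-Ipc2BOMe, allylMgBr, Et2O, 0 °C to rt; 5, −78 °C; then NaOH, H2O2
Reagents that add atoms: allylmagnesium bromide, C=CC[Mg]Br
Why: Brown allylation with the enantiomeric borane: Re-face addition sets C7 anti to C5. The β-silyloxy centre has little influence in the closed boron transition state, so the reagent decides.

Step 6
Reactants: 6 (4R,6R)-8-(benzyloxy)-6-(TBS-oxy)oct-1-en-4-ol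
Product: 7 (4R,6R)-8-(benzyloxy)-4,6-bis(TBS-oxy)oct-1-ene
Conditions: TBSCl, imidazole, DMF, rt
Reagents that add atoms: tert-butyldimethylsilyl chloride, CC(C)(C)[Si](C)(C)Cl
Why: Routine silylation of the new secondary carbinol.

Step 7
Reactants: 7 (4R,6R)-8-(benzyloxy)-4,6-bis(TBS-oxy)oct-1-ene
Product: 8 (3S,5R)-7-(benzyloxy)-3,5-bis(TBS-oxy)heptanal
Conditions: O3, CH2Cl2, −78 °C; PPh3, −78 °C to rt
Reagents that add atoms: ozone, [O-][O+]=O
Why: Ozonolysis with reductive work-up, as in step 4, reveals the C9 aldehyde.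

Step 8
Reactants: 8 (3S,5R)-7-(benzyloxy)-3,5-bis(TBS-oxy)heptanal
Product: 9 (4R,6R,8R)-10-(benzyloxy)-6,8-bis(TBS-oxy)dec-1-en-4-ol
Conditions: (+)-Ipc2BOMe, allylMgBr, Et2O, 0 °C to rt; 8, −78 °C; then NaOH, H2O2
Reagents that add atoms: allylmagnesium bromide, C=CC[Mg]Br
Why: The same borane as in step 5 again adds to the Re face and sets C9 syn to C7 under reagent control (Brown allylation).

Step 9
Reactants: 9 (4R,6R,8R)-10-(benzyloxy)-6,8-bis(TBS-oxy)dec-1-en-4-ol
Product: 10 (4R,6R,8R)-10-(benzyloxy)-4,6,8-tris(TBS-oxy)dec-1-ene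
Conditions: TBSCl, imidazole, DMF, rt
Reagents that add atoms: tert-butyldimethylsilyl chloride, CC(C)(C)[Si](C)(C)Cl
Why: Routine silylation of the C9 carbinol.

Step 10
Reactants: 10 (4R,6R,8R)-10-(benzyloxy)-4,6,8-tris(TBS-oxy)dec-1-ene
Product: 11 (3S,5S,7R)-9-(benzyloxy)-3,5,7-tris(TBS-oxy)nonanal
Conditions: O3, CH2Cl2, −78 °C; PPh3, −78 °C to rt
Reagents that add atoms: ozone, [O-][O+]=O
Why: Ozonolysis with reductive work-up gives the C11 aldehyde.

Step 11
Reactants: 11 (3S,5S,7R)-9-(benzyloxy)-3,5,7-tris(TBS-oxy)nonanal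
Product: 12 (1E,3R,5R,7R)-9-(benzyloxy)-3,5,7-tris(TBS-oxy)nonanal oxime
Conditions: NH2OH·HCl, pyridine, EtOH, rt
Reagents that add atoms: hydroxylamine hydrochloride, NO.Cl
Why: Buffered oxime condensation; the conditions are too mild to eliminate the C9 silyloxy group, and oxime geometry does not matter for step 13.

Step 12
Reactants: 13 (R)-but-3-ene-1,2-diol
Product: 14 (R)-1-(TBS-oxy)but-3-en-2-ol
Conditions: TBSCl (1 equiv), imidazole, CH2Cl2, 0 °C
Reagents that add atoms: tert-butyldimethylsilyl chloride, CC(C)(C)[Si](C)(C)Cl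
Why: The primary hydroxyl is silylated selectively on steric grounds, leaving the allylic C14 hydroxyl free to direct the key step.

Step 13
Reactants: 12 (1E,3R,5R,7R)-9-(benzyloxy)-3,5,7-tris(TBS-oxy)nonanal oxime; 14 (R)-1-(TBS-oxy)but-3-en-2-ol
Product: 18 C3–C15 isoxazoline (13,14-syn; free C14 hydroxyl; C15 primary TBS ether), via hydroximoyl chloride 15 (not isolated), via magnesium alkoxide 16 (not isolated), via nitrile oxide 17 (not isolated)
Conditions: 12, t-BuOCl, CH2Cl2, −78 °C; separately 14 (excess), i-PrOH, EtMgBr, CH2Cl2, 0 °C; combine at −78 °C, warm to rt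
Reagents that add atoms: none
Why: tert-Butyl hypochlorite chlorinates the oxime carbon to hydroximoyl chloride 15, and the magnesium alkoxides in the flask (16 and i-PrOMgBr) remove HCl to release nitrile oxide 17 gradually beside the dipolarophile. The oxygen of 17 binds the magnesium of allylic alkoxide 16, so the concerted, suprafacial [3+2] cycloaddition takes place inside that complex. The closest known reaction type is the magnesium-alkoxide-directed nitrile oxide cycloaddition to secondary allylic alcohols, used as an aldol surrogate. The 2-isoxazoline ring closes in this single cycloaddition: C11–C12 and O–C13 form together in an intermolecular annulation, not in a stepwise cyclisation. The one new stereocentre, C13, is controlled by C14: with the allylic C–H eclipsing the olefin to avoid A(1,3) strain, the chelated dipole can reach only the face syn to the C14 oxygen, which gives the 13,14-syn adduct. The step needs this facial selectivity, which the chelate secures and reinforces by accelerating the directed pathway over the undirected one. It also needs 5-substituted regiochemistry (carbon to the terminal C12, normal for a monosubstituted olefin) and suppression of nitrile oxide dimerisation, secured by slow generation of 17 and an excess of 16. No enolate or free aldehyde is involved, so the β-silyloxy centres cannot eliminate or epimerise.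

Step 14
Reactants: 18 C3–C15 isoxazoline (free C14 hydroxyl)
Product: 19 C3–C15 isoxazoline 14-O-TBS ether
Conditions: TBSOTf, 2,6-lutidine, CH2Cl2, −78 to 0 °C
Reagents that add atoms: tert-butyldimethylsilyl triflate, CC(C)(C)[Si](C)(C)OS(=O)(=O)C(F)(F)F
Why: Silyl triflate with a hindered base caps the secondary C14 hydroxyl, so that only the C13 oxygen can direct the later ketone reduction.

Step 15
Reactants: 19 C3–C15 isoxazoline 14-O-TBS ether
Product: 21 C3–C15 β-hydroxy ketone (11-oxo; 13-hydroxy), via β-hydroxy imine 20 (not isolated)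
Conditions: Mo(CO)6, MeCN/H2O, 80 °C
Reagents that add atoms: water, O
Why: Mo(CO)6 cleaves the weak N–O bond reductively and the β-hydroxy imine is hydrolysed by the water present. This unmasks the aldol without touching benzyl or silyl ethers and without epimerising C13.

Step 16
Reactants: 21 C3–C15 β-hydroxy ketone
Product: 22 C3–C15 11,13-syn diol
Conditions: Et2BOMe, NaBH4, THF/MeOH (4:1), −78 °C; then evaporation from MeOH
Reagents that add atoms: none
Why: Narasaka–Prasad reduction: the boron chelate between the C13 hydroxyl and the C11 ketone takes hydride axially in a half-chair, which sets C11 syn to C13.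

Step 17
Reactants: 22 C3–C15 11,13-syn diol
Product: 23 C3–C15 heptakis-TBS ether (3-O-benzyl)
Conditions: TBSOTf (excess), 2,6-lutidine, CH2Cl2, 0 °C to rt
Reagents that add atoms: tert-butyldimethylsilyl triflate, CC(C)(C)[Si](C)(C)OS(=O)(=O)C(F)(F)F
Why: Excess silyl triflate silylates both hindered secondary hydroxyls; a uniform TBS set allows one fluoride treatment at the end.

Step 18
Reactants: 23 C3–C15 heptakis-TBS ether (3-O-benzyl)
Product: 24 C3 primary alcohol
Conditions: H2 (1 atm), 10% Pd/C, EtOAc, rt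
Reagents that add atoms: none
Why: Hydrogenolysis of the benzyl ether is done here, before any olefin is present; ethyl acetate as solvent keeps the primary TBS ether intact.

Step 19
Reactants: 24 C3 primary alcohol
Product: 25 C3 aldehyde
Conditions: Dess–Martin periodinane, NaHCO3, CH2Cl2, rt
Reagents that add atoms: none
Why: Buffered Dess–Martin oxidation gives the aldehyde under neutral conditions, so the β-silyloxy group at C5 is not eliminated.

Step 20
Reactants: 26 methyl 3-oxooctanoate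
Product: 27 methyl (S)-3-hydroxyoctanoate
Conditions: H2 (50 atm), RuCl2[(S)-BINAP] (cat.), MeOH, 50 °C
Reagents that add atoms: none
Why: Noyori hydrogenation of a β-keto ester: the (S)-BINAP ruthenium dichloride catalyst reduces the chelated ketone on the face that gives the (S)-alcohol, the future C1′.

Step 21
Reactants: 27 methyl (S)-3-hydroxyoctanoate
Product: 28 methyl (S)-3-(TBS-oxy)octanoate
Conditions: TBSCl, imidazole, DMF, rt
Reagents that add atoms: tert-butyldimethylsilyl chloride, CC(C)(C)[Si](C)(C)Cl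
Why: Routine silylation; C1′ carries the same protecting group as the polyol.

Step 22
Reactants: 28 methyl (S)-3-(TBS-oxy)octanoate
Product: 29 (S)-3-(TBS-oxy)octanoic acid
Conditions: LiOH, THF/MeOH/H2O, rt; then 1 M HCl to pH 3
Reagents that add atoms: lithium hydroxide, [Li+].[OH-]
Why: Saponification of an unhindered methyl ester; the carboxylate formed at once is not prone to β-elimination.

Step 23
Reactants: 29 (S)-3-(TBS-oxy)octanoic acid; 30 (R)-4-benzyloxazolidin-2-one
Product: 32 (R)-4-benzyl-3-[(S)-3-(TBS-oxy)octanoyl]oxazolidin-2-one, via mixed pivalic anhydride 31 (not isolated)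
Conditions: PivCl, Et3N, THF, −20 °C; then LiCl, 30, −20 °C to rt
Reagents that add atoms: none
Why: The oxazolidinone is acylated through the mixed pivalic anhydride; LiCl makes it nucleophilic enough that no strong base meets the β-silyloxy acyl group.

Step 24
Reactants: 25 C3 aldehyde; 32 (R)-4-benzyl-3-[(S)-3-(TBS-oxy)octanoyl]oxazolidin-2-one
Product: 34 C1–C15 aldol adduct (2,3-syn; free C3 hydroxyl), via boron Z-enolate 33 (not isolated)
Conditions: 32, Bu2BOTf, Et3N, CH2Cl2, −78 to 0 °C; 25, −78 to 0 °C; pH 7 buffer, MeOH, H2O2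
Reagents that add atoms: none
Why: Evans syn aldol: the Z-boron enolate reacts through a chair Zimmerman–Traxler transition state on the face away from the benzyl group of the (R)-auxiliary, setting C2 and C3 (2,3-syn, 3,5-syn) under auxiliary control. The covalent boron enolate is not expected to expel the β-silyloxy group at low temperature.

Step 25
Reactants: 34 C1–C15 aldol adduct
Product: 35 C1–C15 nonakis-TBS ether (imide at C1)
Conditions: TBSOTf, 2,6-lutidine, CH2Cl2, −78 to 0 °C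
Reagents that add atoms: tert-butyldimethylsilyl triflate, CC(C)(C)[Si](C)(C)OS(=O)(=O)C(F)(F)F
Why: Silyl triflate silylates the hindered C3 aldol hydroxyl under non-basic conditions, so no retro-aldol can occur.

Step 26
Reactants: 35 C1–C15 nonakis-TBS ether
Product: 36 C15 primary alcohol
Conditions: HF·pyridine, pyridine, THF, 0 °C
Reagents that add atoms: none
Why: Buffered HF·pyridine removes the single primary TBS ether faster than the eight secondary ones, a routine steric differentiation.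

Step 27
Reactants: 36 C15 primary alcohol
Product: 37 C15 aldehyde
Conditions: Dess–Martin periodinane, NaHCO3, CH2Cl2, rt
Reagents that add atoms: none
Why: Dess–Martin oxidation gives the α-silyloxy aldehyde without epimerising C14; it is used crude.

Step 28
Reactants: 38 but-2-yn-1-ol
Product: 39 (Z)-3-iodobut-2-en-1-ol
Conditions: Red-Al (NaAlH2(OCH2CH2OMe)2), THF, 0 °C to rt; then I2, −78 to 0 °C
Reagents that add atoms: iodine, II
Why: Chelation-controlled trans-hydroalumination places aluminium on C3 cis to the CH2O group, and iodinolysis with retention gives the (Z)-iodoalkene that carries the future C16=C17 geometry.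

Step 29
Reactants: 39 (Z)-3-iodobut-2-en-1-ol
Product: 41 ethyl (2E,4Z)-5-iodohexa-2,4-dienoate, via (Z)-3-iodobut-2-enal 40 (not isolated)
Conditions: MnO2, Ph3P=CHCO2Et, CH2Cl2, rt
Reagents that add atoms: ethyl (triphenylphosphoranylidene)acetate, CCOC(=O)C=P(c1ccccc1)(c1ccccc1)c1ccccc1
Why: Tandem allylic oxidation and Wittig reaction: the sensitive (Z)-iodoenal is trapped as it forms by the stabilised ylide, which gives the (E)-enoate and leaves the iodoalkene geometry alone.

Step 30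
Reactants: 41 ethyl (2E,4Z)-5-iodohexa-2,4-dienoate
Product: 42 (2E,4Z)-5-iodohexa-2,4-dien-1-ol
Conditions: DIBAL-H (i-Bu2AlH), CH2Cl2, −78 °C; aq. potassium sodium tartrate
Reagents that add atoms: none
Why: DIBAL-H reduces the conjugated ester in the 1,2 sense to the allylic alcohol and does not touch the alkenyl iodide at −78 °C.

Step 31
Reactants: 42 (2E,4Z)-5-iodohexa-2,4-dien-1-ol
Product: 43 triethyl{[(2E,4Z)-5-iodohexa-2,4-dien-1-yl]oxy}silane
Conditions: TESCl, imidazole, CH2Cl2, 0 °C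
Reagents that add atoms: triethylsilyl chloride, CC[Si](Cl)(CC)CC
Why: A primary TES ether can later be removed in the presence of secondary TBS ethers.

Step 32
Reactants: 37 C15 aldehyde; 43 triethyl{[(2E,4Z)-5-iodohexa-2,4-dien-1-yl]oxy}silane
Product: 44 C1–C20 dienyl carbinol (15-hydroxy; 14,15-anti; 16Z,18E; 20-O-TES)
Conditions: CrCl2, NiCl2 (cat.), DMSO, rt
Reagents that add atoms: none
Why: Nozaki–Hiyama–Kishi coupling: nickel-catalysed insertion into the C–I bond and transmetalation to chromium give an alkenyl nucleophile that keeps its geometry and adds only to the aldehyde (imide and silyl ethers are inert). Felkin–Anh attack anti to the α-silyloxy group should favour the 14,15-anti carbinol, and the 16Z geometry is carried over from 43.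

Step 33
Reactants: 44 C1–C20 dienyl carbinol
Product: 45 C1–C20 15-O-TBS ether (20-O-TES)
Conditions: TBSOTf, 2,6-lutidine, CH2Cl2, −78 °C
Reagents that add atoms: tert-butyldimethylsilyl triflate, CC(C)(C)[Si](C)(C)OS(=O)(=O)C(F)(F)F
Why: Silyl triflate silylates the hindered allylic C15 hydroxyl at low temperature; the primary TES ether is stable to these conditions.

Step 34
Reactants: 45 C1–C20 15-O-TBS ether (20-O-TES)
Product: 46 C20 dienol
Conditions: PPTS, MeOH/CH2Cl2, 0 °C
Reagents that add atoms: none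
Why: Mild acid-catalysed methanolysis removes the primary TES ether, while the TBS ethers, including the allylic one at C15, remain.

Step 35
Reactants: 46 C20 dienol
Product: 47 C20 (16Z,18E)-dienal
Conditions: MnO2, CH2Cl2, rt
Reagents that add atoms: none
Why: MnO2 oxidises only the allylic primary alcohol and, being neutral, does not isomerise the diene.

Step 36
Reactants: 47 C20 (16Z,18E)-dienal
Product: 48 C1–C21 (16Z,18E,20E)-21-iodotriene imide
Conditions: CrCl2, CHI3, THF, 0 °C, dark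
Reagents that add atoms: iodoform, IC(I)I
Why: Takai olefination: the geminal dichromium species from iodoform adds to the aldehyde and eliminates to the (E)-iodoalkene; imide and silyl ethers are tolerated.

Step 37
Reactants: 48 C1–C21 iodotriene imide
Product: 50 C1–C21 iodotriene carboxylic acid, via peroxy acid 49 (not isolated)
Conditions: LiOH, H2O2, THF/H2O, 0 °C; Na2SO3; then HCl to pH 4
Reagents that add atoms: hydrogen peroxide, OO
Why: Lithium hydroperoxide attacks the exocyclic imide carbonyl selectively even when it is hindered, and sulfite reduces the peroxy acid; the mild base at 0 °C should not cause β-elimination.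

Step 38
Reactants: 51 ethyl (R)-3-hydroxybutanoate
Product: 53 ethyl (2R,3R)-3-hydroxy-2-methylbutanoate, via dilithio alkoxide enolate 52 (not isolated)
Conditions: LDA (LiN(i-Pr)2, 2.2 equiv), THF, −78 to −20 °C; MeI, DMPU, −78 to 0 °C
Reagents that add atoms: iodomethane, CI
Why: Fráter–Seebach alkylation: the chelated alkoxide enolate is methylated on the face away from the carbinol methyl group, which sets C26 anti to C27.

Step 39
Reactants: 53 ethyl (2R,3R)-3-hydroxy-2-methylbutanoate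
Product: 54 ethyl (2R,3R)-3-(TBS-oxy)-2-methylbutanoate
Conditions: TBSCl, imidazole, DMF, rt
Reagents that add atoms: tert-butyldimethylsilyl chloride, CC(C)(C)[Si](C)(C)Cl
Why: Routine silylation; the hydroxyl has to be masked for the reduction and the two metal-mediated steps that follow.

Step 40
Reactants: 54 ethyl (2R,3R)-3-(TBS-oxy)-2-methylbutanoate
Product: 55 (2R,3R)-3-(TBS-oxy)-2-methylbutanal
Conditions: DIBAL-H (i-Bu2AlH, 1.1 equiv), CH2Cl2, −78 °C; aq. potassium sodium tartrate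
Reagents that add atoms: none
Why: Partial reduction of a β-silyloxy ester stops at the aldehyde because the tetrahedral aluminium intermediate is stable at −78 °C; the aldehyde is used at once to avoid epimerisation at C26.

Step 41
Reactants: 55 (2R,3R)-3-(TBS-oxy)-2-methylbutanal
Product: 56 tert-butyl{[(2R,3S,4E)-5-iodo-3-methylpent-4-en-2-yl]oxy}dimethylsilane
Conditions: CrCl2, CHI3, THF, 0 °C
Reagents that add atoms: iodoform, IC(I)I
Why: Takai olefination gives the (E)-alkenyl iodide (C24=C25) under non-basic conditions that do not epimerise the α-stereocentre.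

Step 42
Reactants: 56 tert-butyl{[(2R,3S,4E)-5-iodo-3-methylpent-4-en-2-yl]oxy}dimethylsilane
Product: 57 tert-butyldimethyl{[(2R,3S,4E,6E)-3-methyl-7-(tributylstannyl)hepta-4,6-dien-2-yl]oxy}silane
Conditions: (E)-Bu3SnCH=CHSnBu3 (excess), PdCl2(MeCN)2 (cat.), DMF, rt
Reagents that add atoms: (E)-1,2-bis(tributylstannyl)ethene, CCCC[Sn](CCCC)(CCCC)/C=C/[Sn](CCCC)(CCCC)CCCC
Why: Stille coupling of the alkenyl iodide with an excess of the symmetrical distannane gives the mono-coupled (E,E)-dienylstannane with retention at both olefins.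

Step 43
Reactants: 57 tert-butyldimethyl{[(2R,3S,4E,6E)-3-methyl-7-(tributylstannyl)hepta-4,6-dien-2-yl]oxy}silane
Product: 58 (2R,3S,4E,6E)-3-methyl-7-(tributylstannyl)hepta-4,6-dien-2-ol
Conditions: TBAF (Bu4NF), THF, rt
Reagents that add atoms: none
Why: Fluoride removes the secondary TBS ether; alkenylstannanes are stable to TBAF.

Step 44
Reactants: 50 C1–C21 iodotriene carboxylic acid; 58 (2R,3S,4E,6E)-3-methyl-7-(tributylstannyl)hepta-4,6-dien-2-ol
Product: 60 seco ester (C21 iodide; C22 stannane), via mixed trichlorobenzoic anhydride 59 (not isolated)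
Conditions: 2,4,6-Cl3C6H2COCl, Et3N, toluene, rt; then 58, DMAP, toluene, rt
Reagents that add atoms: none
Why: Yamaguchi esterification: DMAP attacks the mixed anhydride at the aliphatic carbonyl and the acylpyridinium acylates the C27 alcohol. The intermolecular mode is chosen because both partners are hindered.

Step 45
Reactants: 60 seco ester (C21 iodide; C22 stannane)
Product: 61 nonakis-TBS macrolactone
Conditions: Pd2(dba)3 (cat.), AsPh3, i-Pr2NEt, DMF/THF, rt, high dilution, dark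
Reagents that add atoms: none
Why: Intramolecular Stille coupling: oxidative addition of zerovalent palladium to the trienyl iodide, transmetalation from the dienylstannane and reductive elimination form C21–C22 with retention at every double bond. This closes the 28-membered ring under neutral conditions.

Step 46
Reactants: 61 nonakis-TBS macrolactone
Product: 62 CNP0269947.1
Conditions: HF·pyridine, pyridine, THF, 0 °C to rt, dark
Reagents that add atoms: none
Why: Pyridine-buffered HF·pyridine cleaves all nine TBS ethers. It avoids the base that would open or transacylate the β-hydroxy lactone and the strong acid that would ionise the C15 carbinol.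

## Compound list

1 | 3-(benzyloxy)propan-1-ol | OCCCOCc1ccccc1 | starting material
2 | 3-(benzyloxy)propanal | O=CCCOCc1ccccc1 | intermediate
3 | (S)-1-(benzyloxy)hex-5-en-3-ol | C=CC[C@H](O)CCOCc1ccccc1 | intermediate
4 | (S)-{[1-(benzyloxy)hex-5-en-3-yl]oxy}(tert-butyl)dimethylsilane | C=CC[C@H](O[Si](C)(C)C(C)(C)C)CCOCc1ccccc1 | intermediate
5 | (R)-5-(benzyloxy)-3-(TBS-oxy)pentanal | O=CC[C@H](O[Si](C)(C)C(C)(C)C)CCOCc1ccccc1 | intermediate
6 | (4R,6R)-8-(benzyloxy)-6-(TBS-oxy)oct-1-en-4-ol | C=CC[C@@H](O)C[C@H](O[Si](C)(C)C(C)(C)C)CCOCc1ccccc1 | intermediate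
7 | (4R,6R)-8-(benzyloxy)-4,6-bis(TBS-oxy)oct-1-ene | C=CC[C@@H](O[Si](C)(C)C(C)(C)C)C[C@H](O[Si](C)(C)C(C)(C)C)CCOCc1ccccc1 | intermediate
8 | (3S,5R)-7-(benzyloxy)-3,5-bis(TBS-oxy)heptanal | O=CC[C@@H](O[Si](C)(C)C(C)(C)C)C[C@H](O[Si](C)(C)C(C)(C)C)CCOCc1ccccc1 | intermediate
9 | (4R,6R,8R)-10-(benzyloxy)-6,8-bis(TBS-oxy)dec-1-en-4-ol | C=CC[C@@H](O)C[C@@H](O[Si](C)(C)C(C)(C)C)C[C@H](O[Si](C)(C)C(C)(C)C)CCOCc1ccccc1 | intermediate
10 | (4R,6R,8R)-10-(benzyloxy)-4,6,8-tris(TBS-oxy)dec-1-ene | C=CC[C@@H](O[Si](C)(C)C(C)(C)C)C[C@@H](O[Si](C)(C)C(C)(C)C)C[C@H](O[Si](C)(C)C(C)(C)C)CCOCc1ccccc1 | intermediate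
11 | (3S,5S,7R)-9-(benzyloxy)-3,5,7-tris(TBS-oxy)nonanal (C3–C11 aldehyde) | O=CC[C@@H](O[Si](C)(C)C(C)(C)C)C[C@@H](O[Si](C)(C)C(C)(C)C)C[C@H](O[Si](C)(C)C(C)(C)C)CCOCc1ccccc1 | intermediate
12 | (1E,3R,5R,7R)-9-(benzyloxy)-3,5,7-tris(TBS-oxy)nonanal oxime (C3–C11 aldoxime) | O/N=C/C[C@@H](O[Si](C)(C)C(C)(C)C)C[C@@H](O[Si](C)(C)C(C)(C)C)C[C@H](O[Si](C)(C)C(C)(C)C)CCOCc1ccccc1 | intermediate
13 | (R)-but-3-ene-1,2-diol | OC[C@H](O)C=C | starting material
14 | (R)-1-(TBS-oxy)but-3-en-2-ol (C12–C15) | CC(C)(C)[Si](C)(C)OC[C@H](O)C=C | intermediate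
15 | (Z)-hydroximoyl chloride of 12 (chlorine on C11) | O/N=C(\Cl)C[C@@H](O[Si](C)(C)C(C)(C)C)C[C@@H](O[Si](C)(C)C(C)(C)C)C[C@H](O[Si](C)(C)C(C)(C)C)CCOCc1ccccc1 | intermediate
16 | bromomagnesium alkoxide of 14 | CC(C)(C)[Si](C)(C)OC[C@H](O[Mg]Br)C=C | intermediate
17 | C11 nitrile oxide derived from 12 | [O-][N+]#CC[C@@H](O[Si](C)(C)C(C)(C)C)C[C@@H](O[Si](C)(C)C(C)(C)C)C[C@H](O[Si](C)(C)C(C)(C)C)CCOCc1ccccc1 | intermediate
18 | (1S)-2-(TBS-oxy)-1-[(5S)-3-{(2R,4R,6R)-8-(benzyloxy)-2,4,6-tris(TBS-oxy)octyl}-4,5-dihydroisoxazol-5-yl]ethan-1-ol (C3–C15 isoxazoline; 13,14-syn) | CC(C)(C)[Si](C)(C)OC[C@H](O)[C@@H]1CC(=NO1)C[C@@H](O[Si](C)(C)C(C)(C)C)C[C@@H](O[Si](C)(C)C(C)(C)C)C[C@H](O[Si](C)(C)C(C)(C)C)CCOCc2ccccc2 | intermediate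
19 | 14-O-TBS ether of 18 | CC(C)(C)[Si](C)(C)OC[C@H](O[Si](C)(C)C(C)(C)C)[C@@H]1CC(=NO1)C[C@@H](O[Si](C)(C)C(C)(C)C)C[C@@H](O[Si](C)(C)C(C)(C)C)C[C@H](O[Si](C)(C)C(C)(C)C)CCOCc2ccccc2 | intermediate
20 | C3–C15 β-hydroxy imine (11-imino; 13-hydroxy; otherwise as 21) | CC(C)(C)[Si](C)(C)OC[C@H](O[Si](C)(C)C(C)(C)C)[C@@H](O)CC(=N)C[C@@H](O[Si](C)(C)C(C)(C)C)C[C@@H](O[Si](C)(C)C(C)(C)C)C[C@H](O[Si](C)(C)C(C)(C)C)CCOCc1ccccc1 | intermediate
21 | C3–C15 β-hydroxy ketone: 3-O-Bn; 5,7,9,14,15-penta-O-TBS; 11-oxo; 13-hydroxy; C5, C7, C9, C13, C14 as in 62 | CC(C)(C)[Si](C)(C)OC[C@H](O[Si](C)(C)C(C)(C)C)[C@@H](O)CC(=O)C[C@@H](O[Si](C)(C)C(C)(C)C)C[C@@H](O[Si](C)(C)C(C)(C)C)C[C@H](O[Si](C)(C)C(C)(C)C)CCOCc1ccccc1 | intermediate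
22 | C3–C15 11,13-syn diol: as 21 with a C11 carbinol configured as in 62 | CC(C)(C)[Si](C)(C)OC[C@H](O[Si](C)(C)C(C)(C)C)[C@@H](O)C[C@@H](O)C[C@@H](O[Si](C)(C)C(C)(C)C)C[C@@H](O[Si](C)(C)C(C)(C)C)C[C@H](O[Si](C)(C)C(C)(C)C)CCOCc1ccccc1 | intermediate
23 | C3–C15 chain: 3-O-Bn; 5,7,9,11,13,14,15-hepta-O-TBS; all centres as in 62 | CC(C)(C)[Si](C)(C)OC[C@H](O[Si](C)(C)C(C)(C)C)[C@@H](O[Si](C)(C)C(C)(C)C)C[C@@H](O[Si](C)(C)C(C)(C)C)C[C@@H](O[Si](C)(C)C(C)(C)C)C[C@@H](O[Si](C)(C)C(C)(C)C)C[C@H](O[Si](C)(C)C(C)(C)C)CCOCc1ccccc1 | intermediate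
24 | C3 primary alcohol (23 without benzyl) | CC(C)(C)[Si](C)(C)OC[C@H](O[Si](C)(C)C(C)(C)C)[C@@H](O[Si](C)(C)C(C)(C)C)C[C@@H](O[Si](C)(C)C(C)(C)C)C[C@@H](O[Si](C)(C)C(C)(C)C)C[C@@H](O[Si](C)(C)C(C)(C)C)C[C@H](O[Si](C)(C)C(C)(C)C)CCO | intermediate
25 | C3 aldehyde (C3–C15; hepta-O-TBS) | CC(C)(C)[Si](C)(C)OC[C@H](O[Si](C)(C)C(C)(C)C)[C@@H](O[Si](C)(C)C(C)(C)C)C[C@@H](O[Si](C)(C)C(C)(C)C)C[C@@H](O[Si](C)(C)C(C)(C)C)C[C@@H](O[Si](C)(C)C(C)(C)C)C[C@H](O[Si](C)(C)C(C)(C)C)CC=O | intermediate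
26 | methyl 3-oxooctanoate | CCCCCC(=O)CC(=O)OC | starting material
27 | methyl (S)-3-hydroxyoctanoate | CCCCC[C@H](O)CC(=O)OC | intermediate
28 | methyl (S)-3-(TBS-oxy)octanoate | CCCCC[C@H](O[Si](C)(C)C(C)(C)C)CC(=O)OC | intermediate
29 | (S)-3-(TBS-oxy)octanoic acid | CCCCC[C@H](O[Si](C)(C)C(C)(C)C)CC(=O)O | intermediate
30 | (R)-4-benzyloxazolidin-2-one | O=C1N[C@H](Cc2ccccc2)CO1 | starting material
31 | mixed anhydride of 29 with pivalic acid | CCCCC[C@H](O[Si](C)(C)C(C)(C)C)CC(=O)OC(=O)C(C)(C)C | intermediate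
32 | (R)-4-benzyl-3-[(S)-3-(TBS-oxy)octanoyl]oxazolidin-2-one | CCCCC[C@H](O[Si](C)(C)C(C)(C)C)CC(=O)N1[C@H](Cc2ccccc2)COC1=O | intermediate
33 | dibutylboron Z-enolate of 32 | CCCCC[C@H](O[Si](C)(C)C(C)(C)C)/C=C(\OB(CCCC)CCCC)N1[C@H](Cc2ccccc2)COC1=O | intermediate
34 | C1–C15 aldol adduct: C1 acyl oxazolidinone; 3-hydroxy; 1′,5,7,9,11,13,14,15-octa-O-TBS; 2,3-syn; all centres as in 62 | CC(C)(C)[Si](C)(C)OC[C@H](O[Si](C)(C)C(C)(C)C)[C@@H](O[Si](C)(C)C(C)(C)C)C[C@@H](O[Si](C)(C)C(C)(C)C)C[C@@H](O[Si](C)(C)C(C)(C)C)C[C@@H](O[Si](C)(C)C(C)(C)C)C[C@H](O[Si](C)(C)C(C)(C)C)C[C@H](O)[C@@H]([C@H](CCCCC)O[Si](C)(C)C(C)(C)C)C(=O)N1[C@H](Cc2ccccc2)COC1=O | intermediate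
35 | 3-O-TBS ether of 34 (nona-O-TBS) | CC(C)(C)[Si](C)(C)OC[C@H](O[Si](C)(C)C(C)(C)C)[C@@H](O[Si](C)(C)C(C)(C)C)C[C@@H](O[Si](C)(C)C(C)(C)C)C[C@@H](O[Si](C)(C)C(C)(C)C)C[C@@H](O[Si](C)(C)C(C)(C)C)C[C@H](O[Si](C)(C)C(C)(C)C)C[C@H](O[Si](C)(C)C(C)(C)C)[C@@H]([C@H](CCCCC)O[Si](C)(C)C(C)(C)C)C(=O)N1[C@H](Cc2ccccc2)COC1=O | intermediate
36 | C15 primary alcohol (1′,3,5,7,9,11,13,14-octa-O-TBS; imide at C1) | OC[C@H](O[Si](C)(C)C(C)(C)C)[C@@H](O[Si](C)(C)C(C)(C)C)C[C@@H](O[Si](C)(C)C(C)(C)C)C[C@@H](O[Si](C)(C)C(C)(C)C)C[C@@H](O[Si](C)(C)C(C)(C)C)C[C@H](O[Si](C)(C)C(C)(C)C)C[C@H](O[Si](C)(C)C(C)(C)C)[C@@H]([C@H](CCCCC)O[Si](C)(C)C(C)(C)C)C(=O)N1[C@H](Cc2ccccc2)COC1=O | intermediate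
37 | C15 aldehyde (octa-O-TBS; imide at C1) | O=C[C@H](O[Si](C)(C)C(C)(C)C)[C@@H](O[Si](C)(C)C(C)(C)C)C[C@@H](O[Si](C)(C)C(C)(C)C)C[C@@H](O[Si](C)(C)C(C)(C)C)C[C@@H](O[Si](C)(C)C(C)(C)C)C[C@H](O[Si](C)(C)C(C)(C)C)C[C@H](O[Si](C)(C)C(C)(C)C)[C@@H]([C@H](CCCCC)O[Si](C)(C)C(C)(C)C)C(=O)N1[C@H](Cc2ccccc2)COC1=O | intermediate
38 | but-2-yn-1-ol | CC#CCO | starting material
39 | (Z)-3-iodobut-2-en-1-ol | C/C(I)=C/CO | intermediate
40 | (Z)-3-iodobut-2-enal | C/C(I)=C/C=O | intermediate
41 | ethyl (2E,4Z)-5-iodohexa-2,4-dienoate | C/C(I)=C/C=C/C(=O)OCC | intermediate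
42 | (2E,4Z)-5-iodohexa-2,4-dien-1-ol | C/C(I)=C/C=C/CO | intermediate
43 | triethyl{[(2E,4Z)-5-iodohexa-2,4-dien-1-yl]oxy}silane (C16–C20) | C/C(I)=C/C=C/CO[Si](CC)(CC)CC | intermediate
44 | C1–C20 chain: 15-hydroxy (14,15-anti); 16Z,18E; 20-O-TES; octa-O-TBS; imide at C1 | CC[Si](CC)(CC)OC/C=C/C=C(/C)[C@H](O)[C@H](O[Si](C)(C)C(C)(C)C)[C@@H](O[Si](C)(C)C(C)(C)C)C[C@@H](O[Si](C)(C)C(C)(C)C)C[C@@H](O[Si](C)(C)C(C)(C)C)C[C@@H](O[Si](C)(C)C(C)(C)C)C[C@H](O[Si](C)(C)C(C)(C)C)C[C@H](O[Si](C)(C)C(C)(C)C)[C@@H]([C@H](CCCCC)O[Si](C)(C)C(C)(C)C)C(=O)N1[C@H](Cc2ccccc2)COC1=O | intermediate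
45 | 15-O-TBS ether of 44 | CC[Si](CC)(CC)OC/C=C/C=C(/C)[C@H](O[Si](C)(C)C(C)(C)C)[C@H](O[Si](C)(C)C(C)(C)C)[C@@H](O[Si](C)(C)C(C)(C)C)C[C@@H](O[Si](C)(C)C(C)(C)C)C[C@@H](O[Si](C)(C)C(C)(C)C)C[C@@H](O[Si](C)(C)C(C)(C)C)C[C@H](O[Si](C)(C)C(C)(C)C)C[C@H](O[Si](C)(C)C(C)(C)C)[C@@H]([C@H](CCCCC)O[Si](C)(C)C(C)(C)C)C(=O)N1[C@H](Cc2ccccc2)COC1=O | intermediate
46 | C20 primary dienol (nona-O-TBS; imide at C1) | OC/C=C/C=C(/C)[C@H](O[Si](C)(C)C(C)(C)C)[C@H](O[Si](C)(C)C(C)(C)C)[C@@H](O[Si](C)(C)C(C)(C)C)C[C@@H](O[Si](C)(C)C(C)(C)C)C[C@@H](O[Si](C)(C)C(C)(C)C)C[C@@H](O[Si](C)(C)C(C)(C)C)C[C@H](O[Si](C)(C)C(C)(C)C)C[C@H](O[Si](C)(C)C(C)(C)C)[C@@H]([C@H](CCCCC)O[Si](C)(C)C(C)(C)C)C(=O)N1[C@H](Cc2ccccc2)COC1=O | intermediate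
47 | C20 (16Z,18E)-dienal | O=C/C=C/C=C(/C)[C@H](O[Si](C)(C)C(C)(C)C)[C@H](O[Si](C)(C)C(C)(C)C)[C@@H](O[Si](C)(C)C(C)(C)C)C[C@@H](O[Si](C)(C)C(C)(C)C)C[C@@H](O[Si](C)(C)C(C)(C)C)C[C@@H](O[Si](C)(C)C(C)(C)C)C[C@H](O[Si](C)(C)C(C)(C)C)C[C@H](O[Si](C)(C)C(C)(C)C)[C@@H]([C@H](CCCCC)O[Si](C)(C)C(C)(C)C)C(=O)N1[C@H](Cc2ccccc2)COC1=O | intermediate
48 | C1–C21 (16Z,18E,20E)-21-iodotriene; nona-O-TBS; imide at C1 | I/C=C/C=C/C=C(/C)[C@H](O[Si](C)(C)C(C)(C)C)[C@H](O[Si](C)(C)C(C)(C)C)[C@@H](O[Si](C)(C)C(C)(C)C)C[C@@H](O[Si](C)(C)C(C)(C)C)C[C@@H](O[Si](C)(C)C(C)(C)C)C[C@@H](O[Si](C)(C)C(C)(C)C)C[C@H](O[Si](C)(C)C(C)(C)C)C[C@H](O[Si](C)(C)C(C)(C)C)[C@@H]([C@H](CCCCC)O[Si](C)(C)C(C)(C)C)C(=O)N1[C@H](Cc2ccccc2)COC1=O | intermediate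
49 | C1 peroxy acid corresponding to 50 | I/C=C/C=C/C=C(/C)[C@H](O[Si](C)(C)C(C)(C)C)[C@H](O[Si](C)(C)C(C)(C)C)[C@@H](O[Si](C)(C)C(C)(C)C)C[C@@H](O[Si](C)(C)C(C)(C)C)C[C@@H](O[Si](C)(C)C(C)(C)C)C[C@@H](O[Si](C)(C)C(C)(C)C)C[C@H](O[Si](C)(C)C(C)(C)C)C[C@H](O[Si](C)(C)C(C)(C)C)[C@@H]([C@H](CCCCC)O[Si](C)(C)C(C)(C)C)C(=O)OO | intermediate
50 | C1–C21 iodotriene carboxylic acid (nona-O-TBS) | I/C=C/C=C/C=C(/C)[C@H](O[Si](C)(C)C(C)(C)C)[C@H](O[Si](C)(C)C(C)(C)C)[C@@H](O[Si](C)(C)C(C)(C)C)C[C@@H](O[Si](C)(C)C(C)(C)C)C[C@@H](O[Si](C)(C)C(C)(C)C)C[C@@H](O[Si](C)(C)C(C)(C)C)C[C@H](O[Si](C)(C)C(C)(C)C)C[C@H](O[Si](C)(C)C(C)(C)C)[C@@H]([C@H](CCCCC)O[Si](C)(C)C(C)(C)C)C(=O)O | intermediate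
51 | ethyl (R)-3-hydroxybutanoate | CCOC(=O)C[C@@H](C)O | starting material
52 | dilithio alkoxide enolate of 51 | CCO/C(O[Li])=C/[C@@H](C)O[Li] | intermediate
53 | ethyl (2R,3R)-3-hydroxy-2-methylbutanoate | CCOC(=O)[C@H](C)[C@@H](C)O | intermediate
54 | ethyl (2R,3R)-3-(TBS-oxy)-2-methylbutanoate | CCOC(=O)[C@H](C)[C@@H](C)O[Si](C)(C)C(C)(C)C | intermediate
55 | (2R,3R)-3-(TBS-oxy)-2-methylbutanal | O=C[C@H](C)[C@@H](C)O[Si](C)(C)C(C)(C)C | intermediate
56 | tert-butyl{[(2R,3S,4E)-5-iodo-3-methylpent-4-en-2-yl]oxy}dimethylsilane | I/C=C/[C@H](C)[C@@H](C)O[Si](C)(C)C(C)(C)C | intermediate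
57 | tert-butyldimethyl{[(2R,3S,4E,6E)-3-methyl-7-(tributylstannyl)hepta-4,6-dien-2-yl]oxy}silane | CCCC[Sn](CCCC)(CCCC)/C=C/C=C/[C@H](C)[C@@H](C)O[Si](C)(C)C(C)(C)C | intermediate
58 | (2R,3S,4E,6E)-3-methyl-7-(tributylstannyl)hepta-4,6-dien-2-ol (C22–C27) | CCCC[Sn](CCCC)(CCCC)/C=C/C=C/[C@H](C)[C@@H](C)O | intermediate
59 | mixed anhydride of 50 with 2,4,6-trichlorobenzoic acid | I/C=C/C=C/C=C(/C)[C@H](O[Si](C)(C)C(C)(C)C)[C@H](O[Si](C)(C)C(C)(C)C)[C@@H](O[Si](C)(C)C(C)(C)C)C[C@@H](O[Si](C)(C)C(C)(C)C)C[C@@H](O[Si](C)(C)C(C)(C)C)C[C@@H](O[Si](C)(C)C(C)(C)C)C[C@H](O[Si](C)(C)C(C)(C)C)C[C@H](O[Si](C)(C)C(C)(C)C)[C@@H]([C@H](CCCCC)O[Si](C)(C)C(C)(C)C)C(=O)OC(=O)c1c(Cl)cc(Cl)cc1Cl | intermediate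
60 | seco ester of 50 with 58 (C21 iodide; C22 tributylstannane; nona-O-TBS) | I/C=C/C=C/C=C(/C)[C@H](O[Si](C)(C)C(C)(C)C)[C@H](O[Si](C)(C)C(C)(C)C)[C@@H](O[Si](C)(C)C(C)(C)C)C[C@@H](O[Si](C)(C)C(C)(C)C)C[C@@H](O[Si](C)(C)C(C)(C)C)C[C@@H](O[Si](C)(C)C(C)(C)C)C[C@H](O[Si](C)(C)C(C)(C)C)C[C@H](O[Si](C)(C)C(C)(C)C)[C@@H]([C@H](CCCCC)O[Si](C)(C)C(C)(C)C)C(=O)O[C@H](C)[C@@H](C)/C=C/C=C/[Sn](CCCC)(CCCC)CCCC | intermediate
61 | 1′,3,5,7,9,11,13,14,15-nona-O-TBS ether of 62 | CCCCC[C@H](O[Si](C)(C)C(C)(C)C)[C@H]1C(=O)O[C@H](C)[C@@H](C)/C=C/C=C/C=C/C=C/C=C(/C)[C@H](O[Si](C)(C)C(C)(C)C)[C@H](O[Si](C)(C)C(C)(C)C)[C@@H](O[Si](C)(C)C(C)(C)C)C[C@@H](O[Si](C)(C)C(C)(C)C)C[C@@H](O[Si](C)(C)C(C)(C)C)C[C@@H](O[Si](C)(C)C(C)(C)C)C[C@H](O[Si](C)(C)C(C)(C)C)C[C@@H]1O[Si](C)(C)C(C)(C)C | intermediate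
62 | CNP0269947.1: (3R,4S,6S,8R,10S,12S,14S,15R,16S,17Z,19E,21E,23E,25E,27S,28R)-4,6,8,10,12,14,15,16-octahydroxy-3-[(1S)-1-hydroxyhexyl]-17,27,28-trimethyl-1-oxacyclooctacosa-17,19,21,23,25-pentaen-2-one | CCCCC[C@H](O)[C@H]1C(=O)O[C@H](C)[C@@H](C)/C=C/C=C/C=C/C=C/C=C(/C)[C@H](O)[C@H](O)[C@@H](O)C[C@@H](O)C[C@@H](O)C[C@@H](O)C[C@H](O)C[C@@H]1O | target

## Step count and risk

Total: 46 steps. Longest linear sequence: 31 steps (steps 1–11, 13–19, 24–27, 32–37, 44–46).

**Step 13 (key step).** The nitrile oxide may dimerise to the furoxan faster than it adds. Facial selectivity may also erode if the undirected, non-chelated pathway competes, for instance when alkoxide formation is incomplete.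
Fallback (from 11 and 14, returning at 22): the masked aldol is replaced by a real one. Alkenol 14 is silylated (TBSCl, imidazole) to (R)-3,4-bis(TBS-oxy)but-1-ene F1. Wacker oxidation (PdCl2, CuCl, O2, DMF/H2O) gives (S)-3,4-bis(TBS-oxy)butan-2-one F2. Its diisopinocampheylboron enolate (Ipc2BCl of the enantiomeric series that gives the 9,11-syn sense, Et3N) adds to aldehyde 11 to give the 11-hydroxy-13-oxo compound F3, with C11 under reagent control. Et2BOMe/NaBH4 then reduces the C13 ketone syn to the C11 hydroxyl and gives diol 22.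

**Step 24 (aldol).** The C1′ silyloxy group may be lost by β-elimination during enolisation, the hindered imide may enolise incompletely, or the auxiliary may be mismatched with the two resident stereocentres.
Fallback (from 25 and 32, returning at 35): the potential leaving group is removed from the enolate. Imide 32 is desilylated (HF·pyridine) to (R)-4-benzyl-3-[(S)-3-hydroxyoctanoyl]oxazolidin-2-one F4. Two equivalents of Bu2BOTf with Et3N give its O-borylated Z-enolate, in which the β-oxygen is a boron alkoxide and cannot leave. Aldol addition to 25 gives the 1′,3-diol F5, and TBSOTf/2,6-lutidine on both hydroxyls gives 35.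

**Step 32 (C15–C16 coupling).** Facial selectivity at C15 may be poor if Felkin and anti-Felkin attack compete. Some C16=C17 geometry could also be lost in the alkenyl-metal intermediate.
Fallback (from 44 as obtained, returning at 44): the stereocentre is reset by oxidation and reduction. The mixture of 44 and its C15 epimer F6 is oxidised (Dess–Martin periodinane) to the C15 dienone F7. F7 is reduced under reagent control with the (S)-Me-CBS oxazaborolidine and catecholborane, with the dienyl group acting as the large substituent, to return 44.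

**Step 37 (auxiliary removal).** Hydroperoxide may attack the ring carbonyl of the oxazolidinone, or C2 deprotonation may lead to β-elimination, because the C1 carbonyl is flanked by two silyloxy-bearing branches.
Fallback (from 48, returning at 50): reductive removal, then oxidation. LiBH4 (Et2O, trace water) cleaves the imide to the C1 primary alcohol F8. Dess–Martin oxidation gives the C1 aldehyde F9, and Pinnick oxidation (NaClO2, NaH2PO4, 2-methylbut-2-ene) gives acid 50.

**Step 45 (ring closure).** Oligomerisation, protodestannylation or palladium-mediated E/Z isomerisation of the growing polyene may compete with cyclisation.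
Fallback (from 50 and 58, returning at 61): the order of the two bond formations is reversed. Intermolecular Stille coupling of acid 50 with stannane 58 (Pd2(dba)3, AsPh3, DMF) gives the pentaene seco acid F10. Yamaguchi macrolactonisation at high dilution then gives 61.

## Further compounds

F1 | step 13 | (R)-3,4-bis(TBS-oxy)but-1-ene | CC(C)(C)[Si](C)(C)OC[C@H](O[Si](C)(C)C(C)(C)C)C=C
F2 | step 13 | (S)-3,4-bis(TBS-oxy)butan-2-one | CC(C)(C)[Si](C)(C)OC[C@H](O[Si](C)(C)C(C)(C)C)C(C)=O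
F3 | step 13 | C3–C15 11-hydroxy-13-oxo compound (3-O-Bn; 5,7,9,14,15-penta-O-TBS) | CC(C)(C)[Si](C)(C)OC[C@H](O[Si](C)(C)C(C)(C)C)C(=O)C[C@@H](O)C[C@@H](O[Si](C)(C)C(C)(C)C)C[C@@H](O[Si](C)(C)C(C)(C)C)C[C@H](O[Si](C)(C)C(C)(C)C)CCOCc1ccccc1
F4 | step 24 | (R)-4-benzyl-3-[(S)-3-hydroxyoctanoyl]oxazolidin-2-one | CCCCC[C@H](O)CC(=O)N1[C@H](Cc2ccccc2)COC1=O
F5 | step 24 | C1–C15 aldol adduct with free 1′- and 3-hydroxyls (hepta-O-TBS; imide at C1) | CC(C)(C)[Si](C)(C)OC[C@H](O[Si](C)(C)C(C)(C)C)[C@@H](O[Si](C)(C)C(C)(C)C)C[C@@H](O[Si](C)(C)C(C)(C)C)C[C@@H](O[Si](C)(C)C(C)(C)C)C[C@@H](O[Si](C)(C)C(C)(C)C)C[C@H](O[Si](C)(C)C(C)(C)C)C[C@H](O)[C@@H]([C@H](CCCCC)O)C(=O)N1[C@H](Cc2ccccc2)COC1=O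
F6 | step 32 | C15 epimer of 44 | CC[Si](CC)(CC)OC/C=C/C=C(/C)[C@@H](O)[C@H](O[Si](C)(C)C(C)(C)C)[C@@H](O[Si](C)(C)C(C)(C)C)C[C@@H](O[Si](C)(C)C(C)(C)C)C[C@@H](O[Si](C)(C)C(C)(C)C)C[C@@H](O[Si](C)(C)C(C)(C)C)C[C@H](O[Si](C)(C)C(C)(C)C)C[C@H](O[Si](C)(C)C(C)(C)C)[C@@H]([C@H](CCCCC)O[Si](C)(C)C(C)(C)C)C(=O)N1[C@H](Cc2ccccc2)COC1=O
F7 | step 32 | C15 dienone corresponding to 44 | CC[Si](CC)(CC)OC/C=C/C=C(/C)C(=O)[C@H](O[Si](C)(C)C(C)(C)C)[C@@H](O[Si](C)(C)C(C)(C)C)C[C@@H](O[Si](C)(C)C(C)(C)C)C[C@@H](O[Si](C)(C)C(C)(C)C)C[C@@H](O[Si](C)(C)C(C)(C)C)C[C@H](O[Si](C)(C)C(C)(C)C)C[C@H](O[Si](C)(C)C(C)(C)C)[C@@H]([C@H](CCCCC)O[Si](C)(C)C(C)(C)C)C(=O)N1[C@H](Cc2ccccc2)COC1=O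
F8 | step 37 | C1 primary alcohol of the iodotriene (nona-O-TBS) | I/C=C/C=C/C=C(/C)[C@H](O[Si](C)(C)C(C)(C)C)[C@H](O[Si](C)(C)C(C)(C)C)[C@@H](O[Si](C)(C)C(C)(C)C)C[C@@H](O[Si](C)(C)C(C)(C)C)C[C@@H](O[Si](C)(C)C(C)(C)C)C[C@@H](O[Si](C)(C)C(C)(C)C)C[C@H](O[Si](C)(C)C(C)(C)C)C[C@H](O[Si](C)(C)C(C)(C)C)[C@@H]([C@H](CCCCC)O[Si](C)(C)C(C)(C)C)CO
F9 | step 37 | C1 aldehyde of the iodotriene (nona-O-TBS) | I/C=C/C=C/C=C(/C)[C@H](O[Si](C)(C)C(C)(C)C)[C@H](O[Si](C)(C)C(C)(C)C)[C@@H](O[Si](C)(C)C(C)(C)C)C[C@@H](O[Si](C)(C)C(C)(C)C)C[C@@H](O[Si](C)(C)C(C)(C)C)C[C@@H](O[Si](C)(C)C(C)(C)C)C[C@H](O[Si](C)(C)C(C)(C)C)C[C@H](O[Si](C)(C)C(C)(C)C)[C@@H]([C@H](CCCCC)O[Si](C)(C)C(C)(C)C)C=O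
F10 | step 45 | pentaene seco acid (27-hydroxy; C1 carboxylic acid; nona-O-TBS) | O[C@H](C)[C@@H](C)/C=C/C=C/C=C/C=C/C=C(/C)[C@H](O[Si](C)(C)C(C)(C)C)[C@H](O[Si](C)(C)C(C)(C)C)[C@@H](O[Si](C)(C)C(C)(C)C)C[C@@H](O[Si](C)(C)C(C)(C)C)C[C@@H](O[Si](C)(C)C(C)(C)C)C[C@@H](O[Si](C)(C)C(C)(C)C)C[C@H](O[Si](C)(C)C(C)(C)C)C[C@H](O[Si](C)(C)C(C)(C)C)[C@@H]([C@H](CCCCC)O[Si](C)(C)C(C)(C)C)C(=O)O
A1 | alternative 1 | (4R,6R)-nona-1,8-diene-4,6-diol | C=CC[C@@H](O)C[C@H](O)CC=C
A2 | alternative 1 | propane-1,3-diol | OCCCO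
A3 | alternative 1 | allyl acetate | CC(=O)OCC=C
A4 | alternative 1 | [Ir(cod)Cl]2 | C1=CCCC=CCC1.C1=CCCC=CCC1.[Cl-].[Cl-].[Ir+].[Ir+]
A5 | alternative 2 | 28-membered 18,19-didehydro macrolactone (13,14-acetonide; seven TBS ethers) | CCCCC[C@H](O[Si](C)(C)C(C)(C)C)[C@H]1C(=O)O[C@H](C)[C@@H](C)/C=C/C=C/C=C/C#C/C=C(/C)[C@H](O[Si](C)(C)C(C)(C)C)[C@@H]2OC(C)(C)O[C@H]2C[C@@H](O[Si](C)(C)C(C)(C)C)C[C@@H](O[Si](C)(C)C(C)(C)C)C[C@@H](O[Si](C)(C)C(C)(C)C)C[C@H](O[Si](C)(C)C(C)(C)C)C[C@@H]1O[Si](C)(C)C(C)(C)C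
A6 | alternative 2 | seco ester with two methyl-capped enyne ends | CC#C/C=C(/C)[C@H](O[Si](C)(C)C(C)(C)C)[C@@H]2OC(C)(C)O[C@H]2C[C@@H](O[Si](C)(C)C(C)(C)C)C[C@@H](O[Si](C)(C)C(C)(C)C)C[C@@H](O[Si](C)(C)C(C)(C)C)C[C@H](O[Si](C)(C)C(C)(C)C)C[C@H](O[Si](C)(C)C(C)(C)C)[C@@H]([C@H](CCCCC)O[Si](C)(C)C(C)(C)C)C(=O)O[C@H](C)[C@@H](C)/C=C/C=C/C=C/C#CC
A7 | alternative 2 | but-2-yne | CC#CC
A8 | alternative 2 | [Mo(≡CC6H4OMe)(OSiPh3)3] | COc1ccc(cc1)C#[Mo](O[Si](c1ccccc1)(c1ccccc1)c1ccccc1)(O[Si](c1ccccc1)(c1ccccc1)c1ccccc1)O[Si](c1ccccc1)(c1ccccc1)c1ccccc1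
A9 | alternative 3 | C3–C15 chain with C9 dithiane, C7 TBS ether and free C11 hydroxyl | COc1ccc(COC[C@@H]2OC(C)(C)O[C@H]2C[C@@H](O)CC3(SCCCS3)C[C@@H](O[Si](C)(C)C(C)(C)C)C[C@H](O[Si](C)(C)C(C)(C)C)CCOCc4ccccc4)cc1
A10 | alternative 3 | 2-(tert-butyldimethylsilyl)-1,3-dithiane | CC(C)(C)[Si](C)(C)C1SCCCS1
A11 | alternative 3 | C3–C8 epoxide (5-O-TBS; 3-O-Bn) | C1O[C@H]1C[C@H](O[Si](C)(C)C(C)(C)C)CCOCc2ccccc2
A12 | alternative 3 | C10–C15 epoxide (13,14-acetonide; 15-O-p-methoxybenzyl) | COc1ccc(COC[C@@H]2OC(C)(C)O[C@H]2C[C@@H]3CO3)cc1
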